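Ring numbering used throughout: C1 = carbonyl next to the hydroxylated carbon, C2 = C–OH, C3 = C–CH3, C4 = second carbonyl, C5 = ring-to-ring carbon, C6 = C–CH2CH2Ph; primes mark the second ring.
Retrosynthesis: the C1 oxygens are removed (bis-resorcinol), the rings are reduced to 2-methylcyclohexane-1,3-diones, then C3–C4 and C3'–C4' are cut (twofold Claisen) and last C5–C6 and C5'–C6' (twofold Michael).
Enabling feature: C4–C5–C5'–C4' is the carbon chain of succinic acid, its carboxyl carbons becoming the C4 carbonyls, and O–C2–C3(CH3)–C4–O is a 2-methyl-1,3-dicarbonyl unit that an ethyl ketone and an ester can form by acylation, so the inter-ring bond is bought as the CH2–CH2 bond of diethyl succinate and no biaryl coupling is needed.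
Forward: an enone is made by olefination, two enone units are attached to the succinate α-carbons, both carbocycles close in one Claisen operation, both are aromatised together and both are oxidised at C1 together.
Stereochemistry: the target has no stereocentre; the sp3 centres made on the way (C3, C5, C6 and their primed partners) are carried as mixtures and vanish on aromatisation.
Key step: step 4

Remark: the target SMILES carries no stereodescriptor, so the configuration about the tetra-ortho-substituted ring-to-ring axis is taken as undefined and the racemate is the goal.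

Step 1
Reactants: 1 3-phenylpropanal; 2 diethyl (2-oxobutyl)phosphonate
Product: 3 (E)-7-phenylhept-4-en-3-one
Conditions: LiCl, i-Pr2NEt, MeCN, rt
Reagents that add atoms: none
Why: Horner–Wadsworth–Emmons olefination with a stabilised β-ketophosphonate anion under mild LiCl/amine conditions tolerates the enolisable aldehyde and should give the (E)-enone as the thermodynamically favoured alkene.

Step 2
Reactants: 4 diethyl succinate (diethyl butanedioate)
Product: 5 1,4-diethoxy-1,4-bis(trimethylsilyloxy)buta-1,3-diene (mixture of double-bond isomers)
Conditions: LiN(i-Pr)2 (2.2 equiv), THF, −78 °C; TMSCl (2.5 equiv), −78 °C to rt; filtration under argon, distillation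
Reagents that add atoms: chlorotrimethylsilane (TMSCl), C[Si](C)(C)Cl
Why: Twofold ester enolisation at −78 °C followed by O-silylation of the α-substituted ester enolates (silyl ketene acetal formation) should give the isolable neutral equivalent of the succinate dianion, whose double-bond geometry is of no consequence.

Step 3
Reactants: 5 1,4-diethoxy-1,4-bis(trimethylsilyloxy)buta-1,3-diene; 3 (E)-7-phenylhept-4-en-3-one (2.2 equiv)
Product: 8 diethyl 2,3-bis(5-oxo-1-phenylheptan-3-yl)butanedioate (mixture of diastereomers), via mono-Michael adduct 6 (not isolated), via bis(silyl enol ether) 7 (not isolated)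
Conditions: Tf2NH (3 mol%), CH2Cl2, −78 to −40 °C; then 1 M HCl, THF, 0 °C
Reagents that add atoms: none
Why: In a twofold Mukaiyama–Michael addition catalysed by Me3SiNTf2 (formed in the flask from Tf2NH) the two succinate α-carbons C5 and C5' of the bis(ketene acetal) should attack the β-carbon C6 of the silyl-activated enone with silyl transfer to the enolate oxygen, the silyl enol ether left by the first addition being far less nucleophilic than the remaining ketene acetal so that the second enone is taken up at C5', and the four new stereocentres (C5, C6, C5', C6') are left uncontrolled because all become sp2 in step 5.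

Step 4
Reactants: 8 diethyl 2,3-bis(5-oxo-1-phenylheptan-3-yl)butanedioate
Product: 10 3,3'-dimethyl-6,6'-bis(2-phenylethyl)-[1,1'-bi(cyclohexane)]-2,2',4,4'-tetrone (diastereomer mixture; largely enolised), via mono-cyclised keto ester 9 (not isolated)
Conditions: NaOC2H5 (6 equiv), C2H5OH, reflux; then 2 M HCl, 0 °C
Reagents that add atoms: none
Why: Ethoxide reversibly enolises each ethyl ketone on its CH2CH3 side, and the enolate carbon C3 (C3') adds to the ester carbonyl C4 (C4') of its own half and expels ethoxide, a twofold intramolecular Claisen (Dieckmann-type) condensation of a δ-keto ester, the reaction type by which cyclohexane-1,3-diones such as dimedone are made from Michael adducts. Each ring (atoms C3, C2, C1, C6, C5, C4) closes by a 6-(enolendo)-exo-trig acyl substitution, first to the mono-dione 9 and then to 10. Every 2-methyl-1,3-dione formed is deprotonated at once to its vinylogous carboxylate, which consumes one equivalent of base per ring and pulls the otherwise unfavourable Claisen equilibria forward. The new centres C3 and C3' are enolisable and uncontrolled, and C5, C6, C5', C6' may epimerise; none of them survives aromatisation. The selectivity required is acylation at C3 and not at the other ketone α-carbon C1, whose enolate can reach only the distal ester to give a five-membered 2-acylcyclopentanone (the proximal ester would mean a four-membered ring). This is secured thermodynamically: under the reversible alkoxide conditions the acylcyclopentanone should be reopened by retro-Claisen cleavage while the more acidic cyclohexane-1,3-dione enolate accumulates, and the seven-membered closure of C3 onto C4' is kinetically uncompetitive.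

Step 5
Reactants: 10 3,3'-dimethyl-6,6'-bis(2-phenylethyl)-[1,1'-bi(cyclohexane)]-2,2',4,4'-tetrone
Product: 12 3,3'-dimethyl-6,6'-bis(2-phenylethyl)-[1,1'-biphenyl]-2,2',4,4'-tetrol (racemic about the biaryl axis), via half-aromatised dione 11 (not isolated)
Conditions: 10% Pd/C, p-cymene, reflux (177 °C), argon stream
Reagents that add atoms: none
Why: Heterogeneous catalytic dehydrogenation over Pd/C at high temperature, the standard conversion of cyclohexane-1,3-diones (dihydroresorcinols) into resorcinols, should remove one H2 per ring with aromatisation as the driving force, which erases every sp3 stereocentre and leaves only the racemic biaryl axis.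

Step 6
Reactants: 12 3,3'-dimethyl-6,6'-bis(2-phenylethyl)-[1,1'-biphenyl]-2,2',4,4'-tetrol
Product: 14 4,4'-dihydroxy-5,5'-dimethyl-2,2'-bis(2-phenylethyl)-[1,1'-bi(cyclohexa-1,4-diene)]-3,3',6,6'-tetrone (target CNP0136737.0), via mono-quinone 13 (not isolated)
Conditions: (KSO3)2NO (6 equiv), KH2PO4 buffer, acetone/H2O, 0 °C to rt
Reagents that add atoms: potassium nitrosodisulfonate (KSO3)2NO, [K+].[K+].[O]N(S(=O)(=O)[O-])S(=O)(=O)[O-]
Why: In a Teuber oxidation the nitrosodisulfonate radical abstracts a phenolic hydrogen and a second equivalent couples at C1, the only unsubstituted ring carbon (para to the C4 hydroxyl, ortho to the C2 hydroxyl), and loss of HN(SO3K)2 should give the 2-hydroxy-1,4-benzoquinone, the same tautomeric product arising whichever hydroxyl is oxidised first.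

Compound list
1 | 3-phenylpropanal | O=CCCc1ccccc1 | starting material
2 | diethyl (2-oxobutyl)phosphonate | CCC(=O)CP(=O)(OCC)OCC | starting material
3 | (E)-7-phenylhept-4-en-3-one | CCC(=O)/C=C/CCc1ccccc1 | intermediate
4 | diethyl succinate (diethyl butanedioate) | CCOC(=O)CCC(=O)OCC | starting material
5 | 1,4-diethoxy-1,4-bis(trimethylsilyloxy)buta-1,3-diene (double-bond isomer mixture) | CCOC(O[Si](C)(C)C)=CC=C(OCC)O[Si](C)(C)C | intermediate
6 | mono-Michael adduct: ethyl 2-[2-ethoxy-2-(trimethylsilyloxy)ethenyl]-3-(2-phenylethyl)-5-(trimethylsilyloxy)hept-4-enoate (isomer mixture) | CCOC(=O)C(C=C(OCC)O[Si](C)(C)C)C(CCc1ccccc1)C=C(CC)O[Si](C)(C)C | intermediate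
7 | bis(silyl enol ether): diethyl 2,3-bis[1-phenyl-5-(trimethylsilyloxy)hept-4-en-3-yl]butanedioate (isomer mixture) | CCOC(=O)C(C(CCc1ccccc1)C=C(CC)O[Si](C)(C)C)C(C(CCc1ccccc1)C=C(CC)O[Si](C)(C)C)C(=O)OCC | intermediate
8 | diethyl 2,3-bis(5-oxo-1-phenylheptan-3-yl)butanedioate (diastereomer mixture) | CCOC(=O)C(C(CCc1ccccc1)CC(=O)CC)C(C(CCc1ccccc1)CC(=O)CC)C(=O)OCC | intermediate
9 | mono-cyclised keto ester: ethyl 2-[3-methyl-2,4-dioxo-6-(2-phenylethyl)cyclohexyl]-5-oxo-3-(2-phenylethyl)heptanoate (diastereomer mixture, present as its sodium enolate) | CCOC(=O)C(C(CCc1ccccc1)CC(=O)CC)C1C(=O)C(C)C(=O)CC1CCc1ccccc1 | intermediate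
10 | 3,3'-dimethyl-6,6'-bis(2-phenylethyl)-[1,1'-bi(cyclohexane)]-2,2',4,4'-tetrone (diastereomer mixture, largely enolised) | CC1C(=O)CC(CCc2ccccc2)C(C1=O)C1C(=O)C(C)C(=O)CC1CCc1ccccc1 | intermediate
11 | half-aromatised dione: 4-[2,4-dihydroxy-3-methyl-6-(2-phenylethyl)phenyl]-2-methyl-5-(2-phenylethyl)cyclohexane-1,3-dione (diastereomer mixture) | CC1C(=O)CC(CCc2ccccc2)C(C1=O)c1c(CCc2ccccc2)cc(O)c(C)c1O | intermediate
12 | 3,3'-dimethyl-6,6'-bis(2-phenylethyl)-[1,1'-biphenyl]-2,2',4,4'-tetrol (racemic axis) | Cc1c(O)cc(CCc2ccccc2)c(c1O)-c1c(CCc2ccccc2)cc(O)c(C)c1O | intermediate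
13 | mono-quinone: 5-[2,4-dihydroxy-3-methyl-6-(2-phenylethyl)phenyl]-2-hydroxy-3-methyl-6-(2-phenylethyl)cyclohexa-2,5-diene-1,4-dione | CC1=C(O)C(=O)C(CCc2ccccc2)=C(C1=O)c1c(CCc2ccccc2)cc(O)c(C)c1O | intermediate
14 | 4,4'-dihydroxy-5,5'-dimethyl-2,2'-bis(2-phenylethyl)-[1,1'-bi(cyclohexa-1,4-diene)]-3,3',6,6'-tetrone (CNP0136737.0) | CC1=C(O)C(=O)C(CCc2ccccc2)=C(C2=C(CCc3ccccc3)C(=O)C(O)=C(C)C2=O)C1=O | target

Total step count: 6
Longest linear sequence: 5 steps (steps 1, 3, 4, 5, 6 from 3-phenylpropanal; equally steps 2 to 6 from diethyl succinate)

Steps most likely to fail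

Step 3. The second conjugate addition must occur at a ketene acetal carbon that already carries a branched neighbour, so the reaction may stall at the mono-adduct stage while the electron-rich bis(ketene acetal) is lost to protodesilylation. The fallback forms the C5–C5' bond last instead of first. Setting out from enone 3, a Mukaiyama–Michael addition of the readily available 1-(tert-butyldimethylsilyloxy)-1-ethoxyethene (Tf2NH cat., CH2Cl2, −78 °C) would give ethyl 5-(tert-butyldimethylsilyloxy)-3-(2-phenylethyl)hept-4-enoate F1, in which the ketone stays masked as its silyl enol ether. Deprotonation of the ester with LiN(i-Pr)2 in THF at −78 °C and oxidative enolate coupling with half an equivalent of I2 would then give diethyl 2,3-bis[5-(tert-butyldimethylsilyloxy)-1-phenylhept-4-en-3-yl]butanedioate F2. Treatment with 1 M HCl in THF would unmask both ketones and bring the sequence back to the route at compound 8, without need of compound 5.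

Step 4. Ring closure may run through the wrong enolate (C1 onto the distal ester C4', five-membered ring) and revert only slowly. The sequence may also stop after the first ring, or hot ethoxide may cleave C5–C6 by retro-Michael fragmentation. The fallback closes the same bonds one oxidation level higher, so that aromatisation makes the six-membered closure irreversible. Setting out from bis(silyl enol ether) 7, isolated by a non-aqueous work-up instead of being hydrolysed, Saegusa–Ito oxidation with Pd(OAc)2 in MeCN at rt would give diethyl 2,3-bis(5-oxo-1-phenylhept-3-en-3-yl)butanedioate F3. NaOC2H5 in ethanol would then equilibrate the alkene geometry through the extended enolate and effect the same C3–C4 and C3'–C4' acylations. Each closed ring is now a resorcinol tautomer, so the sequence comes back to the route at compound 12 and spares step 5 as well.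

Step 5. Dehydrogenation of the two congested rings may remain incomplete at the temperature required, hydrogen transfer on the catalyst may strip a ring oxygen, and the 1,4-dicarbonyl array C4/C4' may cyclodehydrate thermally to a furan before aromatisation. The fallback replaces catalytic dehydrogenation by halogenation and dehydrohalogenation at lower temperature under carbonate buffering. Setting out from compound 10, NBS in CH2Cl2 at 0 °C would brominate the enolised diones at C3 and C3' to give 3,3'-dibromo-3,3'-dimethyl-6,6'-bis(2-phenylethyl)-[1,1'-bi(cyclohexane)]-2,2',4,4'-tetrone F4. Heating with LiBr and Li2CO3 in DMF would move bromine from the quaternary C3 to an enolisable ring position and eliminate HBr, returning to the route at compound 12.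

Further compounds
F1 | step 3 | ethyl 5-(tert-butyldimethylsilyloxy)-3-(2-phenylethyl)hept-4-enoate | CCOC(=O)CC(CCc1ccccc1)C=C(CC)O[Si](C)(C)C(C)(C)C
F2 | step 3 | diethyl 2,3-bis[5-(tert-butyldimethylsilyloxy)-1-phenylhept-4-en-3-yl]butanedioate | CCOC(=O)C(C(CCc1ccccc1)C=C(CC)O[Si](C)(C)C(C)(C)C)C(C(CCc1ccccc1)C=C(CC)O[Si](C)(C)C(C)(C)C)C(=O)OCC
F3 | step 4 | diethyl 2,3-bis(5-oxo-1-phenylhept-3-en-3-yl)butanedioate | CCOC(=O)C(C(CCc1ccccc1)=CC(=O)CC)C(C(CCc1ccccc1)=CC(=O)CC)C(=O)OCC
F4 | step 5 | 3,3'-dibromo-3,3'-dimethyl-6,6'-bis(2-phenylethyl)-[1,1'-bi(cyclohexane)]-2,2',4,4'-tetrone | CC1(Br)C(=O)CC(CCc2ccccc2)C(C1=O)C1C(=O)C(C)(Br)C(=O)CC1CCc1ccccc1
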